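**Retrosynthetic overview**
1. Ring B (1,2-dioxane, C3–C6) is cut at O–C3 (6-exo peroxy-Michael addition to a C2=C3 enoate) and at O–C6 (SN2 of hydroperoxide anion on a C6 triflate, inversion). The C6-hydroxy enoate comes from a C3–C6 γ-lactone by lactol Wittig.
2. The C17–C20 Z,E-diene is cut at C17=C18: Z-selective Wittig of a C17 ylide with (E)-hepta-2,6-dienal.
3. Ring A (tetrahydrofuran, O–C7–C8–C9–C10) carries the C8–C9 bond opposite its oxygen. Cutting that bond (hydrogenation, then ring-closing metathesis in reverse) leaves an acyclic ether whose carbinol carbons C7 and C10 each bear a vinyl group.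
4. That bis-allylic ether is cut at O–C7: iridium-catalysed branched allylic etherification of the (R)-C9–C17 allylic alkoxide (C10 from a Sharpless kinetic resolution) with the linear allylic carbonate of the glutamate-derived lactone (C6 from the pool); the catalyst sets C7.
5. Ring order: lactone (bought) → ring A (step 9) → ring B (step 19).

Key step: step 9

**Remarks on the chemistry**
- Atoms are numbered along the chain from the acid carbon C1. The target is (3R,6R,7S,10R,17Z,19E), with a trans-3,6-dioxane and a trans-2,5-tetrahydrofuran.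
- The C6 oxygen and C3 are carried as the γ-lactone of the starting material, and the C17 oxygen as a benzyl ether. One hydrogenation then saturates ring A and frees C17–OH, and one lactol Wittig frees C6–OH together with the enoate.
- Assumption: the (Sa,Sc,Sc) phosphoramidite gives (S) at C7, by analogy with the facial preference of this catalyst family for allyl substituents that outrank vinyl; if the sense is opposite, the enantiomeric ligand is used.

**Route**

Step 1
Reactants: 1 octane-1,8-diol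
Product: 2 8-(benzyloxy)octan-1-ol
Conditions: BnBr (1.1 equiv), Ag2O (1.5 equiv), CH2Cl2, rt
Reagents that add atoms: benzyl bromide, BrCc1ccccc1
Why: Ag2O-mediated Williamson etherification of a symmetrical diol should stop at the mono-ether, since silver coordination activates one hydroxyl at a time.

Step 2
Reactants: 2 8-(benzyloxy)octan-1-ol
Product: 3 8-(benzyloxy)octanal
Conditions: PhI(OAc)2 (1.1 equiv), TEMPO (10 mol %), CH2Cl2, rt
Reagents that add atoms: none
Why: Oxoammonium (TEMPO) oxidation should take the primary alcohol to the aldehyde without over-oxidation and leave the benzyl ether alone.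

Step 3
Reactants: 3 8-(benzyloxy)octanal; 4 vinylmagnesium bromide
Product: 5 rac-10-(benzyloxy)dec-1-en-3-ol
Conditions: THF, −78 → 0 °C; aq NH4Cl
Reagents that add atoms: none
Why: Grignard 1,2-addition to an unhindered aldehyde should give the racemic allylic alcohol (C9, C10 and the carbon later lost as ethylene).

Step 4
Reactants: 5 rac-10-(benzyloxy)dec-1-en-3-ol
Product: 6 (3R)-10-(benzyloxy)dec-1-en-3-ol
Conditions: Ti(OiPr)4 (1.0 equiv), L-(+)-diisopropyl tartrate (1.2 equiv), t-BuOOH (0.6 equiv), 4 Å MS, CH2Cl2, −20 °C, run past half conversion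
Reagents that add atoms: none
Why: In the Sharpless kinetic resolution the L-(+)-tartrate titanium complex should epoxidise the (S)-alk-1-en-3-ol much faster, so the (R)-alcohol (C10) is recovered enantioenriched and separated from the polar epoxy alcohol.

Step 5
Reactants: 7 (5S)-5-(hydroxymethyl)oxolan-2-one; 8 (triphenylphosphoranylidene)acetaldehyde
Product: 10 (2E)-3-[(2S)-5-oxooxolan-2-yl]prop-2-enal, via lactone aldehyde 9 (not isolated)
Conditions: PhI(OAc)2, TEMPO (10 mol %), CH2Cl2, rt; then 8 (1.05 equiv), rt → 40 °C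
Reagents that add atoms: none
Why: TEMPO oxidation followed in the same flask by Wittig olefination with the stabilised formyl ylide should trap the sensitive α-acyloxy aldehyde before it hydrates or epimerises and give the E-enal (C6 unchanged).

Step 6
Reactants: 10 (2E)-3-[(2S)-5-oxooxolan-2-yl]prop-2-enal
Product: 11 (5S)-5-[(1E)-3-hydroxyprop-1-en-1-yl]oxolan-2-one
Conditions: NaBH4, CeCl3·7H2O, MeOH, −40 °C
Reagents that add atoms: none
Why: Luche reduction should reduce the enal 1,2-selectively to the allylic alcohol; the lactone is not touched by NaBH4 at this temperature.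

Step 7
Reactants: 11 (5S)-5-[(1E)-3-hydroxyprop-1-en-1-yl]oxolan-2-one
Product: 12 tert-butyl (2E)-3-[(2S)-5-oxooxolan-2-yl]prop-2-en-1-yl carbonate
Conditions: Boc2O (1.3 equiv), DMAP (10 mol %), CH2Cl2, 0 °C → rt
Reagents that add atoms: di-tert-butyl dicarbonate, CC(C)(C)OC(=O)OC(=O)OC(C)(C)C
Why: DMAP-catalysed acylation of the primary alcohol should give the linear tert-butyl carbonate, whose bulky carbonyl resists exchange with the alkoxide used in step 8.

Step 8
Reactants: 6 (3R)-10-(benzyloxy)dec-1-en-3-ol; 12 tert-butyl (2E)-3-[(2S)-5-oxooxolan-2-yl]prop-2-en-1-yl carbonate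
Product: 15 (5S)-5-[(1S)-1-{[(3R)-10-(benzyloxy)dec-1-en-3-yl]oxy}prop-2-en-1-yl]oxolan-2-one, via lithium alkoxide 13 (not isolated), via copper alkoxide 14 (not isolated)
Conditions: 6 (2.0 equiv), n-BuLi (2.0 equiv), THF, 0 °C; CuI (2.0 equiv), rt; then 12, [Ir(cod)Cl]2 (2 mol %), (Sa,Sc,Sc)-O,O'-(1,1'-binaphthyl-2,2'-diyl) N,N-bis(1-phenylethyl)phosphoramidite (4 mol %), THF, rt
Reagents that add atoms: none
Why: Iridium-catalysed allylic etherification with a soft copper alkoxide should ionise the primary carbonate (not the secondary allylic lactone C–O) and deliver the alkoxide to the substituted allyl terminus, the phosphoramidite setting C7 as (S) under catalyst control while C10 and C6 are untouched; the excess of 6 is recovered.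

Step 9
Reactants: 15 (5S)-5-[(1S)-1-{[(3R)-10-(benzyloxy)dec-1-en-3-yl]oxy}prop-2-en-1-yl]oxolan-2-one
Product: 16 (5S)-5-[(2S,5R)-5-[7-(benzyloxy)heptyl]-2,5-dihydrofuran-2-yl]oxolan-2-one
Conditions: second-generation Grubbs catalyst (H2IMes)(PCy3)Cl2Ru=CHPh (3 mol %), CH2Cl2 (5 mM), 40 °C
Reagents that add atoms: none
Why: The ruthenium benzylidene exchanges onto one monosubstituted vinyl group, the new alkylidene adds [2+2] to the second vinyl group, and cycloreversion of the ruthenacyclobutane forms the C8=C9 bond with loss of ethylene. The closest known reaction type is this very one, ring-closing metathesis of acyclic bis-allylic ethers to 2,5-dihydrofurans. Ring A closes as a five-membered ring through the intramolecular metallacyclobutane, so the ring alkene is necessarily cis and the closure is driven by escape of ethylene. No stereocentre is formed: C7 (step 8) and C10 (step 4) flank the reacting alkenes but are not involved, so the 2,5-trans relationship built into the ether is carried into the ring. The step needs ring closure to beat intermolecular metathesis and ruthenium hydride alkene migration, which high dilution, the five-ring size, two unhindered terminal alkenes and a short reaction time should secure; lactone and benzyl ether are inert.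

Step 10
Reactants: 16 (5S)-5-[(2S,5R)-5-[7-(benzyloxy)heptyl]-2,5-dihydrofuran-2-yl]oxolan-2-one
Product: 17 (5S)-5-[(2S,5R)-5-(7-hydroxyheptyl)oxolan-2-yl]oxolan-2-one
Conditions: H2 (1 atm), Pd/C (10 %), EtOAc, rt
Reagents that add atoms: none
Why: Heterogeneous hydrogenation should saturate the ring alkene and hydrogenolyse the benzyl ether in one operation, freeing C17–OH; the lactone keeps C6–O and C3 masked.

Step 11
Reactants: 17 (5S)-5-[(2S,5R)-5-(7-hydroxyheptyl)oxolan-2-yl]oxolan-2-one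
Product: 18 (5S)-5-[(2S,5R)-5-(7-iodoheptyl)oxolan-2-yl]oxolan-2-one
Conditions: I2, PPh3, imidazole, CH2Cl2, 0 °C → rt
Reagents that add atoms: iodine, II
Why: Appel-type iodination should convert the only hydroxyl, a primary one, into the iodide through its alkoxyphosphonium salt.

Step 12
Reactants: 18 (5S)-5-[(2S,5R)-5-(7-iodoheptyl)oxolan-2-yl]oxolan-2-one
Product: 19 {7-[(2R,5S)-5-[(2S)-5-oxooxolan-2-yl]oxolan-2-yl]heptyl}triphenylphosphonium iodide
Conditions: PPh3 (1.5 equiv), MeCN, 80 °C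
Reagents that add atoms: triphenylphosphine, c1ccccc1P(c1ccccc1)c1ccccc1
Why: SN2 quaternisation of triphenylphosphine by the primary iodide should give the phosphonium salt, purified by trituration.

Step 13
Reactants: 20 pent-4-enal; 8 (triphenylphosphoranylidene)acetaldehyde
Product: 21 (2E)-hepta-2,6-dienal
Conditions: toluene, 80 °C; distillation
Reagents that add atoms: none
Why: Wittig two-carbon homologation with the stabilised formyl ylide should give the E-enal (C18–C24).

Step 14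
Reactants: 19 {7-[(2R,5S)-5-[(2S)-5-oxooxolan-2-yl]oxolan-2-yl]heptyl}triphenylphosphonium iodide; 21 (2E)-hepta-2,6-dienal
Product: 23 (5S)-5-[(2S,5R)-5-[(7Z,9E)-tetradeca-7,9,13-trien-1-yl]oxolan-2-yl]oxolan-2-one, via phosphorus ylide 22 (not isolated)
Conditions: NaN(SiMe3)2 (0.95 equiv), THF, −40 °C; then 21, −78 °C → rt
Reagents that add atoms: none
Why: A non-stabilised ylide under lithium-free conditions should add to the enal under kinetic control to give the new C17=C18 bond Z while the C19=C20 bond stays E; a slight deficit of base keeps the lactone from enolising.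

Step 15
Reactants: 23 (5S)-5-[(2S,5R)-5-[(7Z,9E)-tetradeca-7,9,13-trien-1-yl]oxolan-2-yl]oxolan-2-one
Product: 24 (5S)-5-[(2S,5R)-5-[(7Z,9E)-tetradeca-7,9,13-trien-1-yl]oxolan-2-yl]oxolan-2-ol (both anomers)
Conditions: i-Bu2AlH (1.1 equiv), CH2Cl2, −78 °C
Reagents that add atoms: none
Why: Partial reduction of a γ-lactone by i-Bu2AlH at low temperature should stop at the lactol because the tetrahedral aluminate is stable until work-up; the alkenes are inert.

Step 16
Reactants: 24 (5S)-5-[(2S,5R)-5-[(7Z,9E)-tetradeca-7,9,13-trien-1-yl]oxolan-2-yl]oxolan-2-ol; 25 ethyl (triphenylphosphoranylidene)acetate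
Product: 27 ethyl (2E,6S)-6-hydroxy-6-[(2S,5R)-5-[(7Z,9E)-tetradeca-7,9,13-trien-1-yl]oxolan-2-yl]hex-2-enoate, via open hydroxy aldehyde 26 (not isolated)
Conditions: toluene, PhCO2H (cat.), 50 °C
Reagents that add atoms: none
Why: Wittig olefination of the lactol through its open-chain aldehyde tautomer with a stabilised ylide should give the E-enoate (C1–C3) and free C6–OH under neutral conditions, under which the 5-exo oxa-Michael closure of the hydroxy enoate is slow.

Step 17
Reactants: 27 ethyl (2E,6S)-6-hydroxy-6-[(2S,5R)-5-[(7Z,9E)-tetradeca-7,9,13-trien-1-yl]oxolan-2-yl]hex-2-enoate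
Product: 28 ethyl (2E,6S)-6-[(2S,5R)-5-[(7Z,9E)-tetradeca-7,9,13-trien-1-yl]oxolan-2-yl]-6-{[(trifluoromethyl)sulfonyl]oxy}hex-2-enoate
Conditions: Tf2O (1.2 equiv), 2,6-lutidine, CH2Cl2, −78 → −40 °C; used crude at once
Reagents that add atoms: trifluoromethanesulfonic anhydride, O=S(=O)(OS(=O)(=O)C(F)(F)F)C(F)(F)F
Why: O-Sulfonylation with retention should give a secondary triflate that the β-oxygen of ring A stabilises against ionisation, reactive enough for substitution at 0 °C.

Step 18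
Reactants: 28 ethyl (2E,6S)-6-[(2S,5R)-5-[(7Z,9E)-tetradeca-7,9,13-trien-1-yl]oxolan-2-yl]-6-{[(trifluoromethyl)sulfonyl]oxy}hex-2-enoate
Product: 29 ethyl (2E,6R)-6-hydroperoxy-6-[(2S,5R)-5-[(7Z,9E)-tetradeca-7,9,13-trien-1-yl]oxolan-2-yl]hex-2-enoate
Conditions: H2O2 (50 % aq, 20 equiv), KOH (1.5 equiv), THF, −10 → 0 °C, short reaction time; pH 7 buffer
Reagents that add atoms: hydrogen peroxide, OO
Why: SN2 displacement of a sulfonate by hydroperoxide anion, an alpha-effect nucleophile, should invert C6 to (R), while the cold, brief exposure and the low reactivity of simple enoates toward Weitz–Scheffer epoxidation spare the ester; any hydroperoxide that already closes to the dioxane converges in step 19.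

Step 19
Reactants: 29 ethyl (2E,6R)-6-hydroperoxy-6-[(2S,5R)-5-[(7Z,9E)-tetradeca-7,9,13-trien-1-yl]oxolan-2-yl]hex-2-enoate
Product: 30 ethyl 2-[(3R,6R)-6-[(2S,5R)-5-[(7Z,9E)-tetradeca-7,9,13-trien-1-yl]oxolan-2-yl]-1,2-dioxan-3-yl]acetate
Conditions: Et2NH (cat.), CF3CH2OH, rt
Reagents that add atoms: none
Why: Intramolecular 6-exo-trig peroxy-Michael addition through a chair with the ring A substituent and the acetate arm both equatorial should give the trans (3R,6R) dioxane, and since the addition is reversible (retro-Michael) the diequatorial isomer is also the thermodynamic one.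

Step 20
Reactants: 30 ethyl 2-[(3R,6R)-6-[(2S,5R)-5-[(7Z,9E)-tetradeca-7,9,13-trien-1-yl]oxolan-2-yl]-1,2-dioxan-3-yl]acetate
Product: 31 2-[(3R,6R)-6-[(2S,5R)-5-[(7Z,9E)-tetradeca-7,9,13-trien-1-yl]oxolan-2-yl]-1,2-dioxan-3-yl]acetic acid
Conditions: LiOH (3 equiv), THF/H2O 3:1, 0 °C; then 1 M HCl to pH 3 at 0 °C
Reagents that add atoms: lithium hydroxide, [Li+].[OH-]
Why: Saponification of the unhindered ethyl ester at 0 °C should outpace base-induced Kornblum–DeLaMare cleavage of the dialkyl peroxide and leave the skipped diene and all four stereocentres intact.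

**Compound list**
1 | octane-1,8-diol | OCCCCCCCCO | starting material
2 | 8-(benzyloxy)octan-1-ol | OCCCCCCCCOCc1ccccc1 | intermediate
3 | 8-(benzyloxy)octanal | O=CCCCCCCCOCc1ccccc1 | intermediate
4 | vinylmagnesium bromide | C=C[Mg]Br | starting material
5 | rac-10-(benzyloxy)dec-1-en-3-ol | C=CC(O)CCCCCCCOCc1ccccc1 | intermediate
6 | (3R)-10-(benzyloxy)dec-1-en-3-ol | C=C[C@H](O)CCCCCCCOCc1ccccc1 | intermediate
7 | (5S)-5-(hydroxymethyl)oxolan-2-one | O=C1CC[C@@H](CO)O1 | starting material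
8 | (triphenylphosphoranylidene)acetaldehyde | O=CC=P(c1ccccc1)(c1ccccc1)c1ccccc1 | starting material
9 | (2S)-5-oxooxolane-2-carbaldehyde | O=C[C@@H]1CCC(=O)O1 | intermediate (not isolated)
10 | (2E)-3-[(2S)-5-oxooxolan-2-yl]prop-2-enal | O=C/C=C/[C@@H]1CCC(=O)O1 | intermediate
11 | (5S)-5-[(1E)-3-hydroxyprop-1-en-1-yl]oxolan-2-one | OC/C=C/[C@@H]1CCC(=O)O1 | intermediate
12 | tert-butyl (2E)-3-[(2S)-5-oxooxolan-2-yl]prop-2-en-1-yl carbonate | CC(C)(C)OC(=O)OC/C=C/[C@@H]1CCC(=O)O1 | intermediate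
13 | lithium (3R)-10-(benzyloxy)dec-1-en-3-olate | C=C[C@H]([O-])CCCCCCCOCc1ccccc1.[Li+] | intermediate (not isolated)
14 | copper (3R)-10-(benzyloxy)dec-1-en-3-olate | C=C[C@H](O[Cu])CCCCCCCOCc1ccccc1 | intermediate (not isolated)
15 | (5S)-5-[(1S)-1-{[(3R)-10-(benzyloxy)dec-1-en-3-yl]oxy}prop-2-en-1-yl]oxolan-2-one | C=C[C@@H](CCCCCCCOCc1ccccc1)O[C@@H](C=C)[C@@H]1CCC(=O)O1 | intermediate (key-step precursor)
16 | (5S)-5-[(2S,5R)-5-[7-(benzyloxy)heptyl]-2,5-dihydrofuran-2-yl]oxolan-2-one | c1ccccc1COCCCCCCC[C@@H]1C=C[C@@H]([C@@H]2CCC(=O)O2)O1 | intermediate (key-step product)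
17 | (5S)-5-[(2S,5R)-5-(7-hydroxyheptyl)oxolan-2-yl]oxolan-2-one | OCCCCCCC[C@@H]1CC[C@@H]([C@@H]2CCC(=O)O2)O1 | intermediate
18 | (5S)-5-[(2S,5R)-5-(7-iodoheptyl)oxolan-2-yl]oxolan-2-one | ICCCCCCC[C@@H]1CC[C@@H]([C@@H]2CCC(=O)O2)O1 | intermediate
19 | {7-[(2R,5S)-5-[(2S)-5-oxooxolan-2-yl]oxolan-2-yl]heptyl}triphenylphosphonium iodide | [I-].c1ccccc1[P+](c1ccccc1)(c1ccccc1)CCCCCCC[C@@H]1CC[C@@H]([C@@H]2CCC(=O)O2)O1 | intermediate
20 | pent-4-enal | C=CCCC=O | starting material
21 | (2E)-hepta-2,6-dienal | C=CCC/C=C/C=O | intermediate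
22 | ylide of 19, (5S)-5-[(2S,5R)-5-[7-(triphenylphosphoranylidene)heptyl]oxolan-2-yl]oxolan-2-one | c1ccccc1P(c1ccccc1)(c1ccccc1)=CCCCCCC[C@@H]1CC[C@@H]([C@@H]2CCC(=O)O2)O1 | intermediate (not isolated)
23 | (5S)-5-[(2S,5R)-5-[(7Z,9E)-tetradeca-7,9,13-trien-1-yl]oxolan-2-yl]oxolan-2-one | C=CCC/C=C/C=C\CCCCCC[C@@H]1CC[C@@H]([C@@H]2CCC(=O)O2)O1 | intermediate
24 | (5S)-5-[(2S,5R)-5-[(7Z,9E)-tetradeca-7,9,13-trien-1-yl]oxolan-2-yl]oxolan-2-ol (anomers) | C=CCC/C=C/C=C\CCCCCC[C@@H]1CC[C@@H]([C@@H]2CCC(O)O2)O1 | intermediate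
25 | ethyl (triphenylphosphoranylidene)acetate | CCOC(=O)C=P(c1ccccc1)(c1ccccc1)c1ccccc1 | starting material
26 | (4S)-4-hydroxy-4-[(2S,5R)-5-[(7Z,9E)-tetradeca-7,9,13-trien-1-yl]oxolan-2-yl]butanal | C=CCC/C=C/C=C\CCCCCC[C@@H]1CC[C@@H]([C@@H](O)CCC=O)O1 | intermediate (not isolated)
27 | ethyl (2E,6S)-6-hydroxy-6-[(2S,5R)-5-[(7Z,9E)-tetradeca-7,9,13-trien-1-yl]oxolan-2-yl]hex-2-enoate | C=CCC/C=C/C=C\CCCCCC[C@@H]1CC[C@@H]([C@@H](O)CC/C=C/C(=O)OCC)O1 | intermediate
28 | ethyl (2E,6S)-6-[(2S,5R)-5-[(7Z,9E)-tetradeca-7,9,13-trien-1-yl]oxolan-2-yl]-6-{[(trifluoromethyl)sulfonyl]oxy}hex-2-enoate | C=CCC/C=C/C=C\CCCCCC[C@@H]1CC[C@@H]([C@@H](OS(=O)(=O)C(F)(F)F)CC/C=C/C(=O)OCC)O1 | intermediate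
29 | ethyl (2E,6R)-6-hydroperoxy-6-[(2S,5R)-5-[(7Z,9E)-tetradeca-7,9,13-trien-1-yl]oxolan-2-yl]hex-2-enoate | C=CCC/C=C/C=C\CCCCCC[C@@H]1CC[C@@H]([C@H](OO)CC/C=C/C(=O)OCC)O1 | intermediate
30 | ethyl 2-[(3R,6R)-6-[(2S,5R)-5-[(7Z,9E)-tetradeca-7,9,13-trien-1-yl]oxolan-2-yl]-1,2-dioxan-3-yl]acetate | C=CCC/C=C/C=C\CCCCCC[C@@H]1CC[C@@H]([C@H]2CC[C@H](CC(=O)OCC)OO2)O1 | intermediate
31 | 2-[(3R,6R)-6-[(2S,5R)-5-[(7Z,9E)-tetradeca-7,9,13-trien-1-yl]oxolan-2-yl]-1,2-dioxan-3-yl]acetic acid | C=CCC/C=C/C=C\CCCCCC[C@@H]1CC[C@@H]([C@H]2CC[C@H](CC(=O)O)OO2)O1 | target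

**Step count**
Total: 20 steps. Longest linear sequence: 16 steps (steps 1–4, 8–12, 14–20, from octane-1,8-diol).

**Steps most likely to fail**

1. Step 18 (hydroperoxide substitution at C6). The triflate may ionise with participation of the ring A oxygen, which would give ring expansion or retention at C6. It may also eliminate, or the peroxide anion may attack the enoate before substitution is complete.
Fallback: the C–O–O bond is made before the enoate exists, on a stable mesylate, with a protected peroxide. Setting out from 23, LiAlH4 (THF, 0 °C) should open the lactone to (1S)-1-[(2S,5R)-5-[(7Z,9E)-tetradeca-7,9,13-trien-1-yl]oxolan-2-yl]butane-1,4-diol F1. TBDPSCl and imidazole should silylate the primary hydroxyl to give the C3 silyl ether F2, and MsCl/Et3N the C6 mesylate F3. Substitution with 2-methoxyprop-2-yl hydroperoxide (a known reagent) and CsOH·H2O in DMF should give, with inversion, the (4R)-peroxyketal silyl ether F4. Bu4NF should free the primary alcohol F5, Dess–Martin periodinane with NaHCO3 should give the aldehyde F6, and ylide 25 the peroxyketal enoate F7. AcOH/H2O/THF should then release the hydroperoxide, returning to the route at 29.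

2. Step 8 (iridium etherification). The alkoxide may add to the lactone carbonyl, or catalyst control at C7 may be eroded by the neighbouring C6 acyloxy centre (mismatched pairing, lower branched selectivity).
Fallback: the lactone is carried through the etherification as a base-inert lactol methyl acetal. Setting out from 11, i-Bu2AlH (2.2 equiv, −78 °C) should give (5S)-5-[(1E)-3-hydroxyprop-1-en-1-yl]oxolan-2-ol F8. MeOH with pyridinium p-toluenesulfonate should give the methyl acetal (2E)-3-[(2S)-5-methoxyoxolan-2-yl]prop-2-en-1-ol F9, and Boc2O/DMAP its tert-butyl carbonate F10. Etherification with copper alkoxide 14 under the conditions of step 8 should give the acetal ether F11. Pyridinium p-toluenesulfonate in aqueous acetone should give the lactol ether F12, and Pr4N[RuO4] (cat.) with N-methylmorpholine N-oxide should oxidise it to the lactone, returning to the route at 15.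

3. Step 14 (Z-selective Wittig). Z-selectivity may erode to a mixture with the 17E isomer that is hard to separate, or the base may enolise the lactone or the enal.
Fallback: the diene is assembled by cross-coupling of two geometrically defined alkenyl partners. Setting out from 17, PhI(OAc)2/TEMPO should give 7-[(2R,5S)-5-[(2S)-5-oxooxolan-2-yl]oxolan-2-yl]heptanal F13. Stork–Zhao olefination with (iodomethyl)triphenylphosphonium iodide and NaN(SiMe3)2 (THF, −78 °C) should give the (Z)-vinyl iodide F14. Separately, Cp2Zr(H)Cl-catalysed hydroboration of hex-1-en-5-yne with pinacolborane should give (E)-2-(hexa-1,5-dien-1-yl)-4,4,5,5-tetramethyl-1,3,2-dioxaborolane F15. Suzuki coupling of F14 with F15 (Pd(PPh3)4, K3PO4, THF/H2O, rt) should join C18 to C19 with retention at both alkenes, returning to the route at 23.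

**Further compounds**
F1 | step 18 | (1S)-1-[(2S,5R)-5-[(7Z,9E)-tetradeca-7,9,13-trien-1-yl]oxolan-2-yl]butane-1,4-diol | C=CCC/C=C/C=C\CCCCCC[C@@H]1CC[C@@H]([C@@H](O)CCCO)O1
F2 | step 18 | (1S)-4-[(tert-butyldiphenylsilyl)oxy]-1-[(2S,5R)-5-[(7Z,9E)-tetradeca-7,9,13-trien-1-yl]oxolan-2-yl]butan-1-ol | C=CCC/C=C/C=C\CCCCCC[C@@H]1CC[C@@H]([C@@H](O)CCCO[Si](c2ccccc2)(c2ccccc2)C(C)(C)C)O1
F3 | step 18 | (1S)-4-[(tert-butyldiphenylsilyl)oxy]-1-[(2S,5R)-5-[(7Z,9E)-tetradeca-7,9,13-trien-1-yl]oxolan-2-yl]butyl methanesulfonate | C=CCC/C=C/C=C\CCCCCC[C@@H]1CC[C@@H]([C@@H](OS(C)(=O)=O)CCCO[Si](c2ccccc2)(c2ccccc2)C(C)(C)C)O1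
F4 | step 18 | tert-butyl{[(4R)-4-[(2-methoxypropan-2-yl)peroxy]-4-[(2S,5R)-5-[(7Z,9E)-tetradeca-7,9,13-trien-1-yl]oxolan-2-yl]butyl]oxy}diphenylsilane | C=CCC/C=C/C=C\CCCCCC[C@@H]1CC[C@@H]([C@H](OOC(C)(C)OC)CCCO[Si](c2ccccc2)(c2ccccc2)C(C)(C)C)O1
F5 | step 18 | (4R)-4-[(2-methoxypropan-2-yl)peroxy]-4-[(2S,5R)-5-[(7Z,9E)-tetradeca-7,9,13-trien-1-yl]oxolan-2-yl]butan-1-ol | C=CCC/C=C/C=C\CCCCCC[C@@H]1CC[C@@H]([C@H](OOC(C)(C)OC)CCCO)O1
F6 | step 18 | (4R)-4-[(2-methoxypropan-2-yl)peroxy]-4-[(2S,5R)-5-[(7Z,9E)-tetradeca-7,9,13-trien-1-yl]oxolan-2-yl]butanal | C=CCC/C=C/C=C\CCCCCC[C@@H]1CC[C@@H]([C@H](OOC(C)(C)OC)CCC=O)O1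
F7 | step 18 | ethyl (2E,6R)-6-[(2-methoxypropan-2-yl)peroxy]-6-[(2S,5R)-5-[(7Z,9E)-tetradeca-7,9,13-trien-1-yl]oxolan-2-yl]hex-2-enoate | C=CCC/C=C/C=C\CCCCCC[C@@H]1CC[C@@H]([C@H](OOC(C)(C)OC)CC/C=C/C(=O)OCC)O1
F8 | step 8 | (5S)-5-[(1E)-3-hydroxyprop-1-en-1-yl]oxolan-2-ol | OC/C=C/[C@@H]1CCC(O)O1
F9 | step 8 | (2E)-3-[(2S)-5-methoxyoxolan-2-yl]prop-2-en-1-ol | OC/C=C/[C@@H]1CCC(OC)O1
F10 | step 8 | tert-butyl (2E)-3-[(2S)-5-methoxyoxolan-2-yl]prop-2-en-1-yl carbonate | CC(C)(C)OC(=O)OC/C=C/[C@@H]1CCC(OC)O1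
F11 | step 8 | (2S)-2-[(1S)-1-{[(3R)-10-(benzyloxy)dec-1-en-3-yl]oxy}prop-2-en-1-yl]-5-methoxyoxolane | C=C[C@@H](CCCCCCCOCc1ccccc1)O[C@@H](C=C)[C@@H]1CCC(OC)O1
F12 | step 8 | (5S)-5-[(1S)-1-{[(3R)-10-(benzyloxy)dec-1-en-3-yl]oxy}prop-2-en-1-yl]oxolan-2-ol | C=C[C@@H](CCCCCCCOCc1ccccc1)O[C@@H](C=C)[C@@H]1CCC(O)O1
F13 | step 14 | 7-[(2R,5S)-5-[(2S)-5-oxooxolan-2-yl]oxolan-2-yl]heptanal | O=CCCCCCC[C@@H]1CC[C@@H]([C@@H]2CCC(=O)O2)O1
F14 | step 14 | (5S)-5-[(2S,5R)-5-[(7Z)-8-iodooct-7-en-1-yl]oxolan-2-yl]oxolan-2-one | I/C=C\CCCCCC[C@@H]1CC[C@@H]([C@@H]2CCC(=O)O2)O1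
F15 | step 14 | (E)-2-(hexa-1,5-dien-1-yl)-4,4,5,5-tetramethyl-1,3,2-dioxaborolane | C=CCC/C=C/B1OC(C)(C)C(C)(C)O1
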